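The earlier runs and the new flask are calculated with made-up constants; noise was put on by code.

The meeting began from a count that a closed flask keeps: if each chain begun takes one initiator out of the charge, the average length is monomer in chains divided by the initiator that began chains.

| flask | free monomer | initiator | remark | time |
|---|---|---|---|---|
| grey | 0.011 M | 0.66 mM | run made earlier |  |
| ochre | 0.011 M | 1.7 mM | run made earlier |  |
| winter | 0.011 M | 0.55 mM |  | 2.5 d |
| summer | 0.011 M | 1.2 mM |  | 2.5 d |

| run | time / d | monomer in chains / % |
|---|---|---|
| grey | 0.333 | 18.2 |
| grey | 0.833 | 53.2 |
| grey | 1.67 | 80.7 |
| grey | 2.50 | 91.1 |
| ochre | 0.333 | 37.9 |
| ochre | 0.833 | 77.4 |
| ochre | 1.67 | 90.3 |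
| ochre | 2.50 | 92.2 |

(each reading ± 0.3 percentage points)

- the average divides the monomer in chains by the number of chains begun, living and dead together
- what was read earlier has a scatter of 0.3 percentage points, one standard deviation
- the earlier runs do not show the number of chains; that part of a forecast is a guess

1. which of the two ends with the longer chains by the average number of monomer units in a chain (chains begun, living or dead) ("neither" if they lie within 10 %) (winter / summer / neither)
2. average number of monomer units in a chain (chains begun, living or dead) at the end, winter
3. average number of monomer units in a chain (chains begun, living or dead) at the end, summer

The chair defined the charge ratio ρ, [free monomer]/[initiator] as charged, the usual target degree of polymerisation, and put it at 20.0 for winter and 9.17 for summer. A second member reported that monomer in chains at 2.50 d read 91.1 % in grey and 92.2 % in ochre, although ochre holds 2.58 times the initiator of grey. She therefore proposed freezing that end value and treating the length as end value times ρ. With the grey reading for winter, the meeting's own reckoning came to 18.2, and with the ochre reading for summer, to 8.45. Winter's ρ is larger than summer's by a factor of 2.18, well outside the margin. A third member objected that this counts each charged initiator as one chain, and that, at the same monomer in chains, a smaller share of initiator beginning chains gives a longer average.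

The forecaster, working from her own end values, named winter as the longer, with 18 (range 14 to 24) for winter and 8.5 (6.5 to 12) for summer. She added: “Incomplete initiation would raise these values, and transfer would lower them.”

The flask gives 23.0 for winter and 13.4 for summer, so winter is longer.

    2 living end → dead end B (k = 0.290 /M/min)
    free monomer + initiator → living end + monomer in chains (k = 0.120 /M/min)
    initiator + monomer in chains → spent initiator A (k = 0.0820 /M/min)
    free monomer + living end → monomer in chains + living end, rate k4*[living end]*[free monomer] (k = 2.20 /M/min)

The summer flask run at winter's initiator charge gives 23.0 against 13.4, so the difference in initiator concentration is the main reason for the gap. Monomer in chains times ρ, divided by the length, gives the share of charged initiator that began a chain: 0.770 in winter and 0.640 in summer. The neighbour of summer with 0.044 M of free monomer has ρ of 36.7, 98.3 % of its monomer in chains and a length of 42.2, which makes its share 0.854.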